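**Compound numbers used throughout:** 1 (Z)-1,2-dimethoxyethene; 4 chromium carbene complex; 5 2,6-dimethoxyphenol; 6 trichloroethylene; 7 dichlorovinyl ether; 9 ring F ynol ether; 11 two-ring phenol (rings F–G, also used as D–E and B–C); 12 3,4,5-trimethoxyphenylboronic acid; 13 rings F–H trimer; 15 its boronic acid; 16 silyl ether of 11; 18 its boronic acid; 19 2,4,6-trimethoxyphenol; 20/21 rings A–C silyl ether/phenol; 22/23 rings A–E silyl ether/phenol; 24 per-O-methyl octamer; 25 target. Compounds 2, 3, 8, 10, 14 and 17 are intermediates that are not isolated.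

## Analysis of the target

Target 25 (C48H34O28) is a linear chain of eight benzene rings, A to H, held together only by seven diaryl ether oxygens and carrying 21 free phenolic hydroxyls. It has no stereocentre and no other stereo element, so the whole problem is regiochemical. Ring A is a 2,4,6-trihydroxyphenyl cap and ring H a 3,4,5-trihydroxyphenyl cap. Rings B, D and F are 3,5-dihydroxy-1,4-phenylene units whose C4 oxygen, lying between two hydroxyls, leads to the next ring. Rings C, E and G are pentaoxygenated, with ether oxygens at C1 and C2, hydroxyls at C3 to C5 and one hydrogen at C6. The pyrogallol- and hydroxyquinol-type arrays oxidise readily in air, above all as phenoxides, so all hydroxyls should travel as methyl ethers and be freed last under acid and argon. Two things make the synthesis hard: every ether oxygen sits on at least one carbon flanked by two oxygenated carbons, and the unsymmetrical pentaoxygenated pattern of rings C, E and G is not on offer in cheap aromatics. The strategy rests on ring G (and identically rings E and C): C2 bears an oxygen para to the C5 oxygen and is flanked by C1 (ether to ring F) and C3 (oxygen), while C6 is the only C–H. That is the 4-alkoxyphenol pattern that an alkenyl(alkoxy)carbene (C3, C4, C5), one carbonyl ligand (C2) and a terminal alkyne (C1, C6) assemble, with the ring F aryloxy group as the alkyne substituent. Because the pairs B–C, D–E and F–G are the same two-ring unit, one annulation product can serve three times.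

## Retrosynthetic reasoning

**25 to 24.** The last operation is cleavage of the 21 O–methyl bonds of 24. Methyl ethers are chosen because they survive organolithiums, the chromium carbene, C–H borylation and copper-mediated coupling. A boron Lewis acid removes them without touching aryl–O–aryl bonds, which have no sp3 carbon to attack. The forward step has to be exhaustive and has to keep air away from the product.

**24 to 23 and 15.** The bond between the ring E C2 oxygen and ring F C1 is cut, close to the middle of the chain. The oxygen stays on the five-ring phenol 23 and the carbon becomes the boron-bearing carbon of the three-ring boronic acid 15. This direction puts boron on a carbon with two ortho hydrogens and lets the smaller fragment be used in excess. The forward oxidative coupling has to accept a phenol flanked by an aryloxy and a methoxy group.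

**15 to 13 to 11 and 12.** The C–B bond of 15 goes back to the ring F C1–H of 13, the only C–H in 13 without an ortho substituent, so a sterically governed C–H borylation can find it. Cutting the ring G C2–O to ring H C1 bond of 13 gives phenol 11 and boronic acid 12.

**23 to 22 to 21 and 18; 21 to 20 to 19 and 18.** The ring C C2–O to ring D C1 bond and the ring A O to ring B C1 bond are cut in the same way. Both cuts lead to the same boronic acid 18, in which the phenol oxygen is masked as a silyl ether. A silyl ether is taken instead of a benzyl ether because an unsubstituted phenyl ring would itself be borylated. Compound 18 comes from 16, the silyl ether of 11, by the same C–H borylation. Phenol 11 is therefore the source of rings F–G, D–E and B–C, and the caps come from 19 and 12.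

**11 to 4 and 9 (key disconnection).** Ring G is cut at C5–C6, C1–C2 and C2–C3 into the carbene complex 4 (which supplies C3, C4, C5 and, from one carbonyl ligand, C2) and the ynol ether 9 (which supplies C1 and C6 and brings ring F on oxygen). This is the only place where the pentaoxygenated pattern can be assembled from three small pieces with every oxygen already on its carbon. It also makes the ring F C4–O to ring G C1 ether, whose oxygen is flanked by two methoxy groups, without a coupling. The forward reaction needs one selectivity, the direction of alkyne insertion, and it leaves free exactly the hydroxyl that must next be arylated.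

**9 to 7 to 5 and 6; 4 to 1.** The ynol ether goes back through the dichlorovinyl ether 7 to phenol 5 and 6, so the ring F oxygen pattern is bought. The carbene complex goes back to 1 by vinylic lithiation, addition to a metal carbonyl and O-methylation, so that all three methoxy groups of ring G C3 to C5 are present before the ring exists.

## Alternatives that were turned down

**Alternative 1: biomimetic ortho-quinone oxygenation on ring E.**
- Disconnection: the ring E C5–O bond and the ring E C1–O ether to ring D are both introduced on a pre-formed ring E phenol that already carries the ring F ether, for example 3-[4-(benzyloxy)-3,5-dimethoxyphenoxy]-2-methoxyphenol A2.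
- Forward key step: aerobic copper-mediated ortho-oxygenation of A2 at C5 gives an ortho-quinone. The ring D phenol 4-bromo-2,6-dimethoxyphenol A3 then adds through oxygen at C1, giving 4-[4-(benzyloxy)-3,5-dimethoxyphenoxy]-5-(4-bromo-2,6-dimethoxyphenoxy)-3-methoxycyclohexa-3,5-diene-1,2-dione A1.
- For: air supplies the oxygen and C–H bonds are the handles; the hindered D–O–E ether forms without an aryl–metal coupling; the oxygenation site is unambiguous because only one ortho position of A2 is free.
- Against: in A1 the carbon carrying the ring F aryloxy group is β to the C4 carbonyl, a vinylogous ester carbon, so addition–elimination by the incoming phenoxide can exchange ring F for ring D. A3 is a hindered, weak nucleophile that is itself oxidisable under the conditions. The quinone must be reduced and methylated before it can be carried on. The step installs one oxygen and one ether per ring and would have to be repeated on rings C and G with ever larger, oxidation-sensitive substrates, each needing its ring F-type ether made beforehand.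
- Comparison: alternative 1 is stronger in atom economy and in avoiding a stoichiometric transition metal. The chosen route offers in its place a non-oxidative ring construction in which sterics and alkyne polarisation point the same way, and a stable, fully O-alkylated phenol 11 that is used three times.

**Alternative 2: Danheiser benzannulation on ring B.**
- Disconnection: ring B is cut at C2–C3, C1–C6 and C3–C4 into 4-(benzyloxy)-3-methoxycyclobut-2-en-1-one A5 and 2-(ethynyloxy)-1,3,5-trimethoxybenzene A6.
- Forward key step: heating opens A5 to a vinylketene, which adds to A6; a second 4π opening and a 6π closure give 2-(benzyloxy)-3-methoxy-5-(2,4,6-trimethoxyphenoxy)phenol A4 with the ring A ether in place.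
- For: a reagent-free thermal cascade; the regiochemistry is set by the strong polarisation of the ynol ether toward the ketene carbon; the A–O–B ether, whose oxygen is flanked by two methoxy groups, is made without coupling; the benzyl ether marks the ring B C4 oxygen.
- Against: ring B has the easy, symmetrical pattern, which the chosen route takes at no cost from 5 and 19. The pentaoxygenated rings C, E and G stay unsolved, and the hardest union (ring B C4 oxygen onto an ortho-substituted ring C carbon) is left to conventional coupling. A5 needs several steps, and A6 is a terminal aryl ynol ether just as delicate as 9. The A–B unit occurs once in 25, so A4 cannot be reused, and methylation and debenzylation add steps.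
- Comparison: as an annulation the cascade is probably more dependable than a carbene annulation with a ynol ether, and that point goes to alternative 2. The chosen route instead spends its annulation on the ring whose substitution is the real problem and draws three of the seven ether bonds from it.

**Alternative 3: ruthenium-activated dichloroarene at ring F.**
- Disconnection: the ring F C1–O and C4–O bonds are cut, both to be formed by nucleophilic aromatic substitution on the cationic complex cyclopentadienyl(η6-2,5-dichloro-1,3-dimethoxybenzene)ruthenium hexafluorophosphate A8.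
- Forward key step: the phenoxide of 6-bromo-2,3,4-trimethoxyphenol A9 displaces the unhindered chloride, then the phenoxide of 2-(benzyloxy)-3,4,5-trimethoxyphenol A10 displaces the chloride between the two methoxy groups, giving the complexed rings E–F–G trimer A7, from which the metal is then removed.
- For: the cationic metal makes an electron-rich chloroarene a substrate for addition–elimination at low temperature; this mechanism is less sensitive to ortho substituents on the electrophile than a copper coupling; two ether bonds form in one operation in a convergent three-ring union.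
- Against: stoichiometric ruthenium with complexation and decomplexation steps. The order of the two substitutions rests on sterics alone, and the first substitution makes the ring a poorer electrophile just when the hindered chloride has to react. A9 and A10 are pentasubstituted phenols, so the difficult pattern of rings E and G is moved into multi-step precursor syntheses and not solved. The bromide of A7 must later become the ether to the hindered ring D oxygen.
- Comparison: for hindered ether bonds alternative 3 is stronger than the copper couplings used here. In exchange, the chosen route never couples at a carbon flanked by two methoxy groups (those oxygens arrive with 5 and 19), places boron only on carbons with two ortho hydrogens, and builds ring G with all its oxygens from three small pieces.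

Key step: step 4

**Assumption:** 1, 12 and 19 are taken as purchasable; rings are lettered A to H from the 2,4,6-trihydroxyphenyl end.

## Route

Step 1
Reactants: 1 (Z)-1,2-dimethoxyethene
Product: 4 pentacarbonyl[(2Z)-1,2,3-trimethoxyprop-2-en-1-ylidene]chromium, via (Z)-1,2-dimethoxyethenyllithium 2 (not isolated), via lithium pentacarbonyl(2,3-dimethoxypropenoyl)chromate 3 (not isolated)
Conditions: t-BuLi, THF, −78 °C; Cr(CO)6, THF, −78 → 0 °C; Me3OBF4, CH2Cl2, 0 °C
Reagents that add atoms: chromium hexacarbonyl Cr(CO)6, O=C=[Cr](=C=O)(=C=O)(=C=O)(=C=O)=C=O; trimethyloxonium tetrafluoroborate, C[O+](C)C.F[B-](F)(F)F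
Why: Fischer carbene synthesis; the vinylic hydrogen geminal to oxygen is lithiated with retention of the alkene geometry, the organolithium adds to a CO ligand to give acylchromate 3, and the hard oxonium salt methylates the acyl oxygen.

Step 2
Reactants: 5 2,6-dimethoxyphenol; 6 trichloroethylene
Product: 7 2-{[(E)-1,2-dichloroethenyl]oxy}-1,3-dimethoxybenzene
Conditions: K2CO3, DMF, 70 °C
Reagents that add atoms: none
Why: The base turns 6 into dichloroacetylene in low concentration and the phenoxide of 5 adds across it in trans fashion, the usual first stage of the dichlorovinyl ether route to ynol ethers.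

Step 3
Reactants: 7 2-{[(E)-1,2-dichloroethenyl]oxy}-1,3-dimethoxybenzene
Product: 9 2-(ethynyloxy)-1,3-dimethoxybenzene, via lithium (2,6-dimethoxyphenoxy)ethynide 8 (not isolated)
Conditions: n-BuLi (2.2 equiv), Et2O, −78 → −40 °C; H2O, −78 °C; used at once as a cold solution
Reagents that add atoms: none
Why: Dehydrochlorination to the chloroalkynyl ether and chlorine–lithium exchange give acetylide 8, and cold protonation gives the terminal ynol ether, which the two flanking methoxy groups shield against self-reaction.

Step 4
Reactants: 4 pentacarbonyl[(2Z)-1,2,3-trimethoxyprop-2-en-1-ylidene]chromium; 9 2-(ethynyloxy)-1,3-dimethoxybenzene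
Product: 11 6-(2,6-dimethoxyphenoxy)-2,3,4-trimethoxyphenol, via tricarbonylchromium complex of the phenol 10 (not isolated)
Conditions: THF, 55 °C, Ar; then air, rt
Reagents that add atoms: none
Why: Dötz benzannulation of an alkenyl(alkoxy)carbene complex of zerovalent chromium with a terminal alkyne, here a ynol ether, an uncommon partner for this reaction. Thermal loss of one cis CO from 4 opens a site for 9, which inserts into the Cr=C bond with its terminal carbon bonded to the carbene carbon (ring G C5–C6). A CO ligand then inserts at the aryloxy-bearing carbon to give a chromium-bound dienylketene (C1–C2), and 6π electrocyclisation between the ketene carbon and C3 of the propenylidene chain forms C2–C3 and closes the six-membered carbocycle; tautomerisation gives arene complex 10, and air releases 11. The one selectivity needed is the direction of alkyne insertion: hydrogen against a 2,6-dimethoxyphenoxy group is a large steric difference, and the ynol ether is polarised so that its nucleophilic terminal carbon meets the electrophilic carbene carbon, so both effects place the aryloxy group next to the CO-derived carbon. The (2Z) geometry of 4 puts hydrogen, not methoxy, on the inside of the cyclising terminus. No stereocentre is formed, every ring G carbon arrives oxygenated or as the single C–H, and the only free hydroxyl of 11 is the C2 oxygen that will carry ring H. Air is used for demetalation in place of a stronger oxidant so that the 4-methoxyphenol is not taken on to a quinone.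

Step 5
Reactants: 11 6-(2,6-dimethoxyphenoxy)-2,3,4-trimethoxyphenol; 12 3,4,5-trimethoxyphenylboronic acid
Product: 13 1-(2,6-dimethoxyphenoxy)-3,4,5-trimethoxy-2-(3,4,5-trimethoxyphenoxy)benzene (rings F–G–H)
Conditions: Cu(OAc)2 (1 equiv), pyridine, 4 Å MS, CH2Cl2, air, rt; 12 in excess
Reagents that add atoms: none
Why: Chan–Lam coupling; the electron-rich aryl group of 12, which has no ortho substituent, transmetalates to divalent copper, and C–O reductive elimination from trivalent copper occurs at room temperature without strong base; air returns the copper to the divalent state.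

Step 6
Reactants: 13 rings F–G–H trimer
Product: 15 {3,5-dimethoxy-4-[3,4,5-trimethoxy-2-(3,4,5-trimethoxyphenoxy)phenoxy]phenyl}boronic acid, via pinacol boronate of the trimer 14 (not isolated)
Conditions: [Ir(OMe)(cod)]2 (cat.), 4,4′-di-tert-butyl-2,2′-bipyridine, B2pin2, THF, 80 °C; then NaIO4, NH4OAc, acetone–H2O, rt
Reagents that add atoms: bis(pinacolato)diboron, CC1(C)OB(OC1(C)C)B1OC(C)(C)C(C)(C)O1; water, O
Why: Iridium-catalysed C–H borylation through a trivalent iridium tris(boryl) complex is sterically governed, and ring F C1–H is the only C–H of 13 without an ortho substituent; periodate cleavage of the pinacol in the same flask gives the free boronic acid that the copper coupling prefers.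

Step 7
Reactants: 11 6-(2,6-dimethoxyphenoxy)-2,3,4-trimethoxyphenol
Product: 16 tert-butyl[6-(2,6-dimethoxyphenoxy)-2,3,4-trimethoxyphenoxy]dimethylsilane
Conditions: TBSCl, imidazole, DMF, 40 °C
Reagents that add atoms: tert-butyldimethylsilyl chloride, CC(C)(C)[Si](C)(C)Cl
Why: Standard silylation of a phenol; a silyl ether is used because a benzyl ether would offer unhindered aryl C–H bonds to the borylation catalyst, and it survives borylation, periodate and the room-temperature copper coupling.

Step 8
Reactants: 16 silyl ether of the two-ring phenol
Product: 18 [4-(2-{[tert-butyl(dimethyl)silyl]oxy}-3,4,5-trimethoxyphenoxy)-3,5-dimethoxyphenyl]boronic acid, via pinacol boronate of the silyl ether 17 (not isolated)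
Conditions: [Ir(OMe)(cod)]2 (cat.), 4,4′-di-tert-butyl-2,2′-bipyridine, B2pin2, THF, 80 °C; then NaIO4, NH4OAc, acetone–H2O, rt
Reagents that add atoms: bis(pinacolato)diboron, CC1(C)OB(OC1(C)C)B1OC(C)(C)C(C)(C)O1; water, O
Why: Same C–H borylation and pinacol cleavage as in step 6; the C–H para to the ether oxygen on the dimethoxyphenoxy ring is again the only one without an ortho substituent, and buffered periodate leaves the aryl silyl ether intact.

Step 9
Reactants: 19 2,4,6-trimethoxyphenol; 18 silyl-protected two-ring boronic acid
Product: 20 tert-butyl{6-[2,6-dimethoxy-4-(2,4,6-trimethoxyphenoxy)phenoxy]-2,3,4-trimethoxyphenoxy}dimethylsilane (rings A–B–C)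
Conditions: Cu(OAc)2 (1 equiv), pyridine, 4 Å MS, CH2Cl2, air, rt
Reagents that add atoms: none
Why: Chan–Lam coupling; the ring A oxygen arrives on the phenol, so no coupling is needed at a carbon flanked by two methoxy groups, and the para methoxy group of 19 blocks oxidative C–C dimerisation.

Step 10
Reactants: 20 rings A–B–C silyl ether
Product: 21 6-[2,6-dimethoxy-4-(2,4,6-trimethoxyphenoxy)phenoxy]-2,3,4-trimethoxyphenol
Conditions: Bu4NF, AcOH, THF, 0 °C
Reagents that add atoms: none
Why: Fluoride-driven Si–O cleavage of an aryl silyl ether; the acetic acid buffer keeps the electron-rich phenol protonated and so limits its oxidation.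

Step 11
Reactants: 21 rings A–B–C phenol; 18 silyl-protected two-ring boronic acid
Product: 22 rings A–E silyl ether (21 with its hydroxyl oxygen bonded to the boron-bearing carbon of 18)
Conditions: Cu(OAc)2 (1 equiv), pyridine, 4 Å MS, CH2Cl2, air, rt; 18 in excess
Reagents that add atoms: none
Why: Chan–Lam coupling of the same type as step 5 (phenol flanked by aryloxy and methoxy, unhindered boron-bearing carbon), forming the ring C C2–O to ring D C1 bond.

Step 12
Reactants: 22 rings A–E silyl ether
Product: 23 rings A–E phenol, 6-[2,6-dimethoxy-4-(2,3,4-trimethoxy-6-{2,6-dimethoxy-4-(2,4,6-trimethoxyphenoxy)phenoxy}phenoxy)phenoxy]-2,3,4-trimethoxyphenol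
Conditions: Bu4NF, AcOH, THF, 0 °C
Reagents that add atoms: none
Why: Buffered fluoride desilylation as in step 10, freeing the ring E C2 hydroxyl.

Step 13
Reactants: 23 rings A–E phenol; 15 rings F–G–H boronic acid
Product: 24 per-O-methyl octamer (the henicosamethyl ether of the target)
Conditions: Cu(OAc)2 (1 equiv), pyridine, 4 Å MS, CH2Cl2, air, rt; 15 in excess
Reagents that add atoms: none
Why: Chan–Lam coupling forming the ring E C2–O to ring F C1 bond; the cheaper three-ring boronic acid is used in excess, and its boron-bearing carbon has two ortho hydrogens.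

Step 14
Reactants: 24 per-O-methyl octamer
Product: 25 target (CNP0206369.0)
Conditions: BBr3 (excess), CH2Cl2, −78 °C → rt; degassed H2O, Ar
Reagents that add atoms: none
Why: Lewis acid demethylation; each methoxy oxygen binds boron and bromide attacks the methyl carbon, while the diaryl ether bonds have no sp3 carbon and stay intact; hydrolysis of the aryl borates gives the polyphenol, which has no stereocentre to disturb.

## Compound list

1 | (Z)-1,2-dimethoxyethene | CO/C=C\OC | starting material
2 | (Z)-1,2-dimethoxyethenyllithium | CO/C=C(\OC)[Li] | intermediate (not isolated)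
3 | lithium pentacarbonyl[(2Z)-2,3-dimethoxyprop-2-enoyl]chromate | CO/C=C(\OC)C([O-])=[Cr](=C=O)(=C=O)(=C=O)(=C=O)=C=O.[Li+] | intermediate (not isolated)
4 | pentacarbonyl[(2Z)-1,2,3-trimethoxyprop-2-en-1-ylidene]chromium | CO/C=C(\OC)C(OC)=[Cr](=C=O)(=C=O)(=C=O)(=C=O)=C=O | intermediate
5 | 2,6-dimethoxyphenol | COc1cccc(OC)c1O | starting material
6 | trichloroethylene | ClC=C(Cl)Cl | starting material
7 | 2-{[(E)-1,2-dichloroethenyl]oxy}-1,3-dimethoxybenzene | Cl/C=C(/Cl)Oc1c(OC)cccc1OC | intermediate
8 | lithium (2,6-dimethoxyphenoxy)ethynide | [Li]C#COc1c(OC)cccc1OC | intermediate (not isolated)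
9 | 2-(ethynyloxy)-1,3-dimethoxybenzene | C#COc1c(OC)cccc1OC | intermediate
10 | tricarbonyl{η6-[6-(2,6-dimethoxyphenoxy)-2,3,4-trimethoxyphenol]}chromium | COc1cc(Oc2c(OC)cccc2OC)c(O)c(OC)c1OC.O=C=[Cr](=C=O)=C=O | intermediate (not isolated)
11 | 6-(2,6-dimethoxyphenoxy)-2,3,4-trimethoxyphenol | COc1cc(Oc2c(OC)cccc2OC)c(O)c(OC)c1OC | intermediate
12 | 3,4,5-trimethoxyphenylboronic acid | COc1cc(B(O)O)cc(OC)c1OC | starting material
13 | 1-(2,6-dimethoxyphenoxy)-3,4,5-trimethoxy-2-(3,4,5-trimethoxyphenoxy)benzene | COc1cc(Oc2c(OC)cccc2OC)c(Oc2cc(OC)c(OC)c(OC)c2)c(OC)c1OC | intermediate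
14 | pinacol ester of 15 | COc1cc(Oc2c(OC)cc(B3OC(C)(C)C(C)(C)O3)cc2OC)c(Oc2cc(OC)c(OC)c(OC)c2)c(OC)c1OC | intermediate (not isolated)
15 | {3,5-dimethoxy-4-[3,4,5-trimethoxy-2-(3,4,5-trimethoxyphenoxy)phenoxy]phenyl}boronic acid | COc1cc(Oc2c(OC)cc(B(O)O)cc2OC)c(Oc2cc(OC)c(OC)c(OC)c2)c(OC)c1OC | intermediate
16 | tert-butyl[6-(2,6-dimethoxyphenoxy)-2,3,4-trimethoxyphenoxy]dimethylsilane | COc1cc(Oc2c(OC)cccc2OC)c(O[Si](C)(C)C(C)(C)C)c(OC)c1OC | intermediate
17 | pinacol ester of 18 | COc1cc(Oc2c(OC)cc(B3OC(C)(C)C(C)(C)O3)cc2OC)c(O[Si](C)(C)C(C)(C)C)c(OC)c1OC | intermediate (not isolated)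
18 | [4-(2-{[tert-butyl(dimethyl)silyl]oxy}-3,4,5-trimethoxyphenoxy)-3,5-dimethoxyphenyl]boronic acid | COc1cc(Oc2c(OC)cc(B(O)O)cc2OC)c(O[Si](C)(C)C(C)(C)C)c(OC)c1OC | intermediate
19 | 2,4,6-trimethoxyphenol | COc1cc(OC)c(O)c(OC)c1 | starting material
20 | tert-butyl{6-[2,6-dimethoxy-4-(2,4,6-trimethoxyphenoxy)phenoxy]-2,3,4-trimethoxyphenoxy}dimethylsilane | COc1cc(OC)c(Oc2cc(OC)c(Oc3cc(OC)c(OC)c(OC)c3O[Si](C)(C)C(C)(C)C)c(OC)c2)c(OC)c1 | intermediate
21 | 6-[2,6-dimethoxy-4-(2,4,6-trimethoxyphenoxy)phenoxy]-2,3,4-trimethoxyphenol | COc1cc(OC)c(Oc2cc(OC)c(Oc3cc(OC)c(OC)c(OC)c3O)c(OC)c2)c(OC)c1 | intermediate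
22 | rings A–E pentamer, ring E C2 tert-butyldimethylsilyl ether, all other oxygens methylated | COc1cc(OC)c(Oc2cc(OC)c(Oc3cc(OC)c(OC)c(OC)c3Oc3cc(OC)c(Oc4cc(OC)c(OC)c(OC)c4O[Si](C)(C)C(C)(C)C)c(OC)c3)c(OC)c2)c(OC)c1 | intermediate
23 | rings A–E pentamer phenol, 6-[2,6-dimethoxy-4-(2,3,4-trimethoxy-6-{2,6-dimethoxy-4-(2,4,6-trimethoxyphenoxy)phenoxy}phenoxy)phenoxy]-2,3,4-trimethoxyphenol | COc1cc(OC)c(Oc2cc(OC)c(Oc3cc(OC)c(OC)c(OC)c3Oc3cc(OC)c(Oc4cc(OC)c(OC)c(OC)c4O)c(OC)c3)c(OC)c2)c(OC)c1 | intermediate
24 | per-O-methyl octamer (henicosamethyl ether of 25) | COc1cc(OC)c(Oc2cc(OC)c(Oc3cc(OC)c(OC)c(OC)c3Oc3cc(OC)c(Oc4cc(OC)c(OC)c(OC)c4Oc4cc(OC)c(Oc5cc(OC)c(OC)c(OC)c5Oc5cc(OC)c(OC)c(OC)c5)c(OC)c4)c(OC)c3)c(OC)c2)c(OC)c1 | intermediate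
25 | CNP0206369.0, the eight-ring polyphenol | Oc1cc(O)c(Oc2cc(O)c(Oc3cc(O)c(O)c(O)c3Oc3cc(O)c(Oc4cc(O)c(O)c(O)c4Oc4cc(O)c(Oc5cc(O)c(O)c(O)c5Oc5cc(O)c(O)c(O)c5)c(O)c4)c(O)c3)c(O)c2)c(O)c1 | target

## Step count and least certain steps

Total step count: 14. Longest linear sequence: 11 steps (5 → 7 → 9 → 11 → 16 → 18 → 20 → 21 → 22 → 23 → 24 → 25, that is steps 2, 3, 4, 7, 8, 9, 10, 11, 12, 13, 14).

**Step 4 (key step).** The donor-substituted alkenyl group stabilises the carbene and slows CO loss, so the temperature needed may let the terminal ynol ether oligomerise before it is captured. After alkyne insertion, the new carbene carbon is stabilised by the aryloxy group and may be slow to insert CO, so the sequence may stall or take up a second alkyne. Demetalation may over-oxidise the 4-methoxyphenol. The fallback sets out from 5 and comes back at 11, building ring G from a bought benzene. Purchased 5-bromo-1,2,3-trimethoxybenzene F1 is formylated at one of its two equivalent free positions (Cl2CHOMe, TiCl4, CH2Cl2, 0 °C, Rieche formylation) to 6-bromo-2,3,4-trimethoxybenzaldehyde F2. Ullmann coupling of 5 with F2 (CuI, N,N-dimethylglycine, Cs2CO3, dioxane, 100 °C), assisted by the ortho formyl group, gives 6-(2,6-dimethoxyphenoxy)-2,3,4-trimethoxybenzaldehyde F3. Baeyer–Villiger oxidation (mCPBA, CH2Cl2) gives 6-(2,6-dimethoxyphenoxy)-2,3,4-trimethoxyphenyl formate F4, and K2CO3 in MeOH releases 11.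

**Step 1.** The lithiated enol ether has lithium anti to the β-methoxy group, so β-elimination of lithium methoxide can compete with trapping, and metalation may be incomplete. The fallback sets out from 1 and returns at 4 without an organolithium. C-acylation of 1 with trichloroacetyl chloride and pyridine gives (3Z)-1,1,1-trichloro-3,4-dimethoxybut-3-en-2-one F5. Haloform cleavage with aqueous NaOH gives (2Z)-2,3-dimethoxyprop-2-enoic acid F6, and oxalyl chloride gives (2Z)-2,3-dimethoxyprop-2-enoyl chloride F7. Acylation of K2Cr(CO)5 (from Cr(CO)6 and KC8) gives potassium pentacarbonyl[(2Z)-2,3-dimethoxyprop-2-enoyl]chromate F8, and O-methylation with Me3OBF4 gives 4.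

**Step 3.** The terminal aryl ynol ether may polymerise or hydrate during concentration and storage. The fallback sets out from 8 and returns at 9. The acetylide is quenched with Me3SiCl to give [(2,6-dimethoxyphenoxy)ethynyl]trimethylsilane F9, which can be purified and stored. F9 is desilylated with catalytic K2CO3 in MeOH at 0 °C immediately before step 4, and 9 is used as a solution.

**Step 13 (the most exposed of the four couplings of this type).** The phenol of 23 is flanked on both sides and very electron-rich, so transmetalation and reductive elimination may be slower than protodeboronation or homocoupling of 15, and the oxidative medium may attack the phenol. The fallback sets out from 15 and returns at 24 by a non-oxidative coupling. Ipso-bromination of 15 (CuBr2, MeOH–H2O, 80 °C) gives 1-(4-bromo-2,6-dimethoxyphenoxy)-3,4,5-trimethoxy-2-(3,4,5-trimethoxyphenoxy)benzene F10. Ullmann coupling of F10 with 23 (CuI, picolinic acid, K3PO4, DMSO, 90 °C, Ar) gives 24.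

**Step 14.** Removal of 21 methyl groups may stop short, giving mixtures of partial ethers, and the polyphenol may oxidise during work-up and purification. The fallback sets out from 24 and returns at 25 through a stable derivative. After the BBr3 treatment the crude material is acetylated (Ac2O, pyridine) to the henicosaacetate of 25 F11, which can be chromatographed and checked for completeness. F11 is then deacetylated with HCl in MeOH under argon to give 25.

## Further compounds

F1 | step 4 | 5-bromo-1,2,3-trimethoxybenzene (purchased) | COc1cc(Br)cc(OC)c1OC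
F2 | step 4 | 6-bromo-2,3,4-trimethoxybenzaldehyde | COc1cc(Br)c(C=O)c(OC)c1OC
F3 | step 4 | 6-(2,6-dimethoxyphenoxy)-2,3,4-trimethoxybenzaldehyde | COc1cc(Oc2c(OC)cccc2OC)c(C=O)c(OC)c1OC
F4 | step 4 | 6-(2,6-dimethoxyphenoxy)-2,3,4-trimethoxyphenyl formate | COc1cc(Oc2c(OC)cccc2OC)c(OC=O)c(OC)c1OC
F5 | step 1 | (3Z)-1,1,1-trichloro-3,4-dimethoxybut-3-en-2-one | CO/C=C(\OC)C(=O)C(Cl)(Cl)Cl
F6 | step 1 | (2Z)-2,3-dimethoxyprop-2-enoic acid | CO/C=C(\OC)C(O)=O
F7 | step 1 | (2Z)-2,3-dimethoxyprop-2-enoyl chloride | CO/C=C(\OC)C(Cl)=O
F8 | step 1 | potassium pentacarbonyl[(2Z)-2,3-dimethoxyprop-2-enoyl]chromate | CO/C=C(\OC)C([O-])=[Cr](=C=O)(=C=O)(=C=O)(=C=O)=C=O.[K+]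
F9 | step 3 | [(2,6-dimethoxyphenoxy)ethynyl]trimethylsilane | COc1cccc(OC)c1OC#C[Si](C)(C)C
F10 | step 13 | 1-(4-bromo-2,6-dimethoxyphenoxy)-3,4,5-trimethoxy-2-(3,4,5-trimethoxyphenoxy)benzene | COc1cc(Oc2c(OC)cc(Br)cc2OC)c(Oc2cc(OC)c(OC)c(OC)c2)c(OC)c1OC
F11 | step 14 | henicosaacetate of 25 | CC(=O)Oc1cc(OC(C)=O)c(Oc2cc(OC(C)=O)c(Oc3cc(OC(C)=O)c(OC(C)=O)c(OC(C)=O)c3Oc3cc(OC(C)=O)c(Oc4cc(OC(C)=O)c(OC(C)=O)c(OC(C)=O)c4Oc4cc(OC(C)=O)c(Oc5cc(OC(C)=O)c(OC(C)=O)c(OC(C)=O)c5Oc5cc(OC(C)=O)c(OC(C)=O)c(OC(C)=O)c5)c(OC(C)=O)c4)c(OC(C)=O)c3)c(OC(C)=O)c2)c(OC(C)=O)c1
A1 | alternative 1 | 4-[4-(benzyloxy)-3,5-dimethoxyphenoxy]-5-(4-bromo-2,6-dimethoxyphenoxy)-3-methoxycyclohexa-3,5-diene-1,2-dione | COC1=C(Oc2cc(OC)c(OCc3ccccc3)c(OC)c2)C(Oc2c(OC)cc(Br)cc2OC)=CC(=O)C1=O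
A2 | alternative 1 | 3-[4-(benzyloxy)-3,5-dimethoxyphenoxy]-2-methoxyphenol | COc1c(O)cccc1Oc1cc(OC)c(OCc2ccccc2)c(OC)c1
A3 | alternative 1 | 4-bromo-2,6-dimethoxyphenol | COc1cc(Br)cc(OC)c1O
A4 | alternative 2 | 2-(benzyloxy)-3-methoxy-5-(2,4,6-trimethoxyphenoxy)phenol | COc1cc(Oc2c(OC)cc(OC)cc2OC)cc(O)c1OCc1ccccc1
A5 | alternative 2 | 4-(benzyloxy)-3-methoxycyclobut-2-en-1-one (racemic) | COC1=CC(=O)C1OCc1ccccc1
A6 | alternative 2 | 2-(ethynyloxy)-1,3,5-trimethoxybenzene | C#COc1c(OC)cc(OC)cc1OC
A7 | alternative 3 | cyclopentadienyl ruthenium hexafluorophosphate complex of the rings E–F–G trimer (ring E bromide, ring G benzyl ether) | COc1cc(Br)c(Oc2cc(OC)c(Oc3cc(OC)c(OC)c(OC)c3OCc3ccccc3)c(OC)c2)c(OC)c1OC.[Ru+2].c1cc[cH-]c1.F[P-](F)(F)(F)(F)F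
A8 | alternative 3 | cyclopentadienyl(η6-2,5-dichloro-1,3-dimethoxybenzene)ruthenium hexafluorophosphate | COc1cc(Cl)cc(OC)c1Cl.[Ru+2].c1cc[cH-]c1.F[P-](F)(F)(F)(F)F
A9 | alternative 3 | 6-bromo-2,3,4-trimethoxyphenol | COc1cc(Br)c(O)c(OC)c1OC
A10 | alternative 3 | 2-(benzyloxy)-3,4,5-trimethoxyphenol | COc1cc(O)c(OCc2ccccc2)c(OC)c1OC
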